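**Retrosynthetic overview**
1. Target 23 ⇒ protected ester 22, from which one acidolysis frees CO2H, CHO and OH. 22 is cut at C3'–C4' of the acyl chain: a mixed Kolbe electrolysis of hemisuccinate 14 with (Z)-acid 21, in which both carbons are born as radicals by loss of CO2.
2. Enabling feature: the ester O on C10 of the cyclohexene ring carries C1'(=O)–C2'H2–C3'H2, a succinyl unit short of one carboxyl, so C3' can come from a hemisuccinate. C4' is insulated from the C9'=C10' Z-alkene by four CH2 groups. The only other carboxyl (C15 on ring carbon C8) is vinylic and can be masked.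
3. 14 ⇒ succinic anhydride 13 + endo-allylic alcohol 12. 12 ⇒ oxidation-only elaboration of an intact cedrane: C2–H → C2=C3 → C12 enal → (2S)-aldehyde; C8–OAc → C8=C9; C15H3 → CO2t-Bu; C10H2 → C=O → (10S)-OH.
4. Rings: cyclopentane A (C1–C5), cyclopentane B (C1, C5, C6, C7, C11) and six-membered ring C (C1, C10, C9, C8, C7, C11) are not built. They are bought in (+)-cedryl acetate 1, which fixes C1, C5 and C7. The only ring formed is the temporary dioxolane on C12 (step 5), opened again in step 17.
5. 21 ⇒ Z-selective Wittig reaction of the ylide from 7-bromoheptanoic acid 18 with aldehyde 17 from heptane-1,7-diol 15.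

Key step: step 16

Remark on numbering: cedrane numbering is used for the core.
- C1 is the spiro quaternary carbon, C2 bears the formyl carbon C12, C5 is the ring-fusion CH, and C6 is CMe2.
- C7 is the bridgehead CH, C8=C9 is the alkene with carboxyl carbon C15 on C8, C10 is the carbinol carbon, and C11 is the CH2 bridge.
- Primed numbers belong to the acyl chain.

Assumption: commercial crystalline (+)-cedryl acetate is the natural (1S,2R,5S,7R,8R) enantiomer. Its C1, C5 and C7 have the same spatial arrangement as in the target.

**Step 1**
Reactants: 1 (+)-cedryl acetate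
Product: 2 2-hydroxycedryl acetate (tertiary OH at C2 on the face of the C11 bridge)
Conditions: methyl(trifluoromethyl)dioxirane (ca. 0.5 M in CF3COCH3, 1.3 equiv), CH2Cl2, −20 to 0 °C
Reagents that add atoms: methyl(trifluoromethyl)dioxirane, CC1(OO1)C(F)(F)F
Why: Dioxirane C–H hydroxylation (concerted O insertion with retention, so the OH takes the place of H-2) should single out C2–H, the only tertiary C–H that is both remote from the acetate and exposed, since C7–H is a bridgehead next to the electron-withdrawing C8–OAc and C5–H points into the pocket under ring C.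

**Step 2**
Reactants: 2 2-hydroxycedryl acetate
Product: 3 cedr-2-en-8-yl acetate (trisubstituted C2=C3 alkene)
Conditions: Burgess reagent (1.5 equiv), toluene, 60 °C
Reagents that add atoms: none
Why: Burgess dehydration (syn Ei elimination of the sulfamate) should take the nearly eclipsed cis H-3 and give the Zaitsev C2=C3 alkene, C1 being quaternary, while the neutral conditions leave the tertiary acetate untouched and the C2 stereocentre is erased on purpose.

**Step 3**
Reactants: 3 cedr-2-en-8-yl acetate
Product: 4 8-acetoxycedr-2-en-12-al
Conditions: SeO2 (1.3 equiv), pyridine (2 equiv), 1,4-dioxane, 80 °C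
Reagents that add atoms: selenium dioxide, O=[Se]=O
Why: Riley allylic oxidation acts at the more substituted alkene terminus C2, whose only allylic hydrogens are those of the C12 methyl group because C1 is quaternary, the same pattern as in the oxidation of α-pinene to myrtenal.

**Step 4**
Reactants: 4 8-acetoxycedr-2-en-12-al
Product: 5 (2S)-8-acetoxycedran-12-al (formyl group on the face of the C11 bridge)
Conditions: H2 (1 atm), 10% Pd/C, EtOAc, rt
Reagents that add atoms: none
Why: Heterogeneous syn hydrogenation of the only C=C should deliver H2 to the ring-A face opposite the quasi-axial C11 bridge on C1, which puts H-2 on the C10 side and the formyl group on the C11 side (2S), and this quasi-equatorial aldehyde should also be the more stable epimer, so later enolisation cannot erode it.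

**Step 5**
Reactants: 5 (2S)-8-acetoxycedran-12-al
Product: 7 (2S)-12,12-ethylenedioxycedr-8-ene, via dioxolane acetate 6 (not isolated)
Conditions: HOCH2CH2OH (5 equiv), p-TsOH·H2O (15 mol %), benzene, reflux, Dean–Stark
Reagents that add atoms: ethylene glycol, OCCO
Why: Acid-catalysed acetalisation with azeotropic removal of water is followed in the same flask by E1 loss of acetic acid from the tertiary C8 acetate through the cedryl cation, which under equilibrating conditions should end as the trisubstituted C8=C9 alkene (C7=C8 would violate Bredt's rule), as in the acid dehydration of cedrol to α-cedrene.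

**Step 6**
Reactants: 7 (2S)-12,12-ethylenedioxycedr-8-ene
Product: 8 (2S)-12,12-ethylenedioxycedr-8-en-15-al
Conditions: SeO2 (1.3 equiv), pyridine (2 equiv), 1,4-dioxane, 80 °C
Reagents that add atoms: selenium dioxide, O=[Se]=O
Why: Riley allylic oxidation again acts at the more substituted terminus C8, where only the C15 methyl group can take part because an ene reaction of the bridgehead C7–H is forbidden by Bredt's rule, and the pyridine buffer protects the dioxolane.

**Step 7**
Reactants: 8 (2S)-12,12-ethylenedioxycedr-8-en-15-al
Product: 9 (2S)-12,12-ethylenedioxycedr-8-en-15-oic acid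
Conditions: NaClO2, NaH2PO4, 2-methyl-2-butene, t-BuOH/H2O, 0 °C to rt
Reagents that add atoms: sodium chlorite, [Na+].[O-]Cl=O
Why: Pinnick oxidation converts the enal into the enoic acid without touching the C8=C9 bond (hypochlorous acid is scavenged), and the buffered medium is too weakly acidic to open the dioxolane.

**Step 8**
Reactants: 9 (2S)-12,12-ethylenedioxycedr-8-en-15-oic acid
Product: 10 tert-butyl (2S)-12,12-ethylenedioxycedr-8-en-15-oate
Conditions: Cl3CC(=NH)Ot-Bu (2.5 equiv), cyclohexane/CH2Cl2, rt
Reagents that add atoms: tert-butyl 2,2,2-trichloroacetimidate, CC(C)(C)OC(=N)C(Cl)(Cl)Cl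
Why: O-tert-butylation with the trichloroacetimidate (transfer of the tert-butyl cation, promoted by the substrate acid itself) avoids attack at the hindered carbonyl and needs no strong acid, so the dioxolane stays.

**Step 9**
Reactants: 10 tert-butyl (2S)-12,12-ethylenedioxycedr-8-en-15-oate
Product: 11 tert-butyl (2S)-12,12-ethylenedioxy-10-oxocedr-8-en-15-oate
Conditions: Rh2(cap)4 (1 mol %), t-BuOOH (70% aq, 10 equiv), 1,2-dichloroethane, 40 °C
Reagents that add atoms: tert-butyl hydroperoxide, CC(C)(C)OO
Why: Dirhodium caprolactamate/TBHP allylic oxidation, a reaction type known to turn cyclohexene-1-carboxylates and enones into their γ-oxo derivatives, can act only at C10, the sole allylic CH2, because C7–H is a bridgehead held orthogonal to the π system and the selective peroxyl radical should spare the stronger acetal C–H.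

**Step 10**
Reactants: 11 tert-butyl (2S)-12,12-ethylenedioxy-10-oxocedr-8-en-15-oate
Product: 12 tert-butyl (2S,10S)-12,12-ethylenedioxy-10-hydroxycedr-8-en-15-oate (OH endo, towards the C5–C6 bridge)
Conditions: NaBH4, CeCl3·7H2O, MeOH, −78 to −20 °C
Reagents that add atoms: none
Why: Luche reduction is 1,2-selective, and hydride should arrive from the exo face (side of the C11 bridge) because the endo face of C10 is blocked by the endo H-5 and the endo methyl group on C6, which sets the endo (10S) alcohol.

**Step 11**
Reactants: 12 tert-butyl (2S,10S)-12,12-ethylenedioxy-10-hydroxycedr-8-en-15-oate; 13 succinic anhydride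
Product: 14 C10 hydrogen succinate of 12
Conditions: DMAP (1 equiv), Et3N (3 equiv), CH2Cl2, 40 °C; aq. citric acid work-up
Reagents that add atoms: none
Why: DMAP-catalysed ring opening of the cyclic anhydride by the hindered secondary alcohol installs C1'–C3' plus the sacrificial carboxyl group in one step with retention at C10, since only the O–H bond is broken.

**Step 12**
Reactants: 15 heptane-1,7-diol
Product: 16 7-(tert-butyldimethylsilyloxy)heptan-1-ol
Conditions: TBSCl (1 equiv), imidazole, 15 (3 equiv), THF/DMF, 0 °C to rt
Reagents that add atoms: tert-butyldimethylsilyl chloride, CC(C)(C)[Si](C)(C)Cl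
Why: Statistical monosilylation of a symmetrical diol used in excess should give mainly the mono-ether, and the surplus diol is washed out with water.

**Step 13**
Reactants: 16 7-(tert-butyldimethylsilyloxy)heptan-1-ol
Product: 17 7-(tert-butyldimethylsilyloxy)heptanal
Conditions: TEMPO (10 mol %), PhI(OAc)2 (1.1 equiv), CH2Cl2, rt
Reagents that add atoms: none
Why: Oxoammonium (TEMPO/PhI(OAc)2) oxidation stops at the aldehyde and tolerates the silyl ether.

**Step 14**
Reactants: 18 7-bromoheptanoic acid
Product: 19 (6-carboxyhexyl)triphenylphosphonium bromide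
Conditions: PPh3, MeCN, reflux
Reagents that add atoms: triphenylphosphine, c1ccc(cc1)P(c1ccccc1)c1ccccc1
Why: SN2 quaternisation of triphenylphosphine by the primary bromide gives the crystalline phosphonium salt.

**Step 15**
Reactants: 19 (6-carboxyhexyl)triphenylphosphonium bromide; 17 7-(tert-butyldimethylsilyloxy)heptanal
Product: 21 (Z)-14-(tert-butyldimethylsilyloxy)tetradec-7-enoic acid, via sodium ylide carboxylate 20 (not isolated)
Conditions: NaHMDS (2.1 equiv), THF, 0 °C; then 17, −78 °C to rt; aq. citric acid work-up
Reagents that add atoms: none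
Why: Wittig olefination with a non-stabilised ylide under lithium-free conditions proceeds through the kinetically favoured cis-oxaphosphetane and should set the Z geometry of the future C9'=C10' bond.

**Step 16**
Reactants: 14 C10 hydrogen succinate of 12; 21 (Z)-14-(tert-butyldimethylsilyloxy)tetradec-7-enoic acid
Product: 22 fully protected target (C10 (9Z)-16-silyloxyhexadec-9-enoate, C15 tert-butyl ester, C12 dioxolane)
Conditions: undivided cell, Pt anode/Pt cathode, 14 (1 equiv) + 21 (5 equiv), KOH (10 mol % of total acid), MeOH, constant current ca. 0.25 A cm−2, 20–35 °C, until the solution turns slightly alkaline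
Reagents that add atoms: none
Why: Both carboxylates are discharged at the platinum anode at high current density, lose CO2 and give the primary radicals •C3'H2–C2'H2–C1'(=O)O–C10 and •C4'H2(CH2)4CH=CH(CH2)6OTBS, which combine in the dense radical layer at the electrode to form the C3'–C4' bond while protons are reduced to H2 at the cathode. The closest known reaction type is the mixed (crossed) Kolbe electrolysis of dicarboxylic acid half-esters with long-chain (Z)-alkenoic acids, the classical chain extension of unsaturated fatty acids that keeps the alkene geometry. No ring is closed and no stereocentre is made; the five core stereocentres and the Z-alkene are spectators because neither radical is allylic or attached to a stereocentre. Hetero- versus homo-coupling is statistical, so the cheap acid 21 is used in five-fold excess and its symmetrical dimer is removed by chromatography. Chemoselectivity rests on the substrate: 14 holds a single free aliphatic carboxyl group (C15 is a tert-butyl enoate, C12 a dioxolane), primary radicals are not over-oxidised to cations (no Hofer–Moest products), and the ring C8=C9 enoate is β-substituted and shielded. The unimolecular escapes, 6-exo attack of C4' on C9'=C10' and lactonising 6-exo attack of C3' on ring carbon C9 through the disfavoured E-ester rotamer, should be orders of magnitude slower than radical–radical coupling at the electrode.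

**Step 17**
Reactants: 22 fully protected target
Product: 23 target, (1S,2S,5S,7R,10S)-2-formyl-10-[(9Z)-16-hydroxyhexadec-9-enoyloxy]-6,6-dimethyltricyclo[5.3.1.0(1,5)]undec-8-ene-8-carboxylic acid
Conditions: TFA/H2O (9:1), CH2Cl2, 0 °C to rt
Reagents that add atoms: water, O
Why: One acidolysis should cleave the tert-butyl ester (alkyl–oxygen fission), the dioxolane and the primary silyl ether, while the C10 allylic ester does not ionise because its allyl cation would be conjugated with the carboxyl group, the isolated Z-alkene is inert in the cold, and C2 already holds its more stable configuration anti to the C10 acyloxy group.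

**Compound list**
1 | (+)-cedryl acetate | CC1(C)[C@H]2C[C@@]3(CC[C@@]2(C)OC(C)=O)[C@H](C)CC[C@@H]13 | starting material
2 | 2-hydroxycedryl acetate | CC1(C)[C@H]2C[C@@]3(CC[C@@]2(C)OC(C)=O)[C@](O)(C)CC[C@@H]13 | intermediate
3 | cedr-2-en-8-yl acetate | CC1(C)[C@H]2C[C@@]3(CC[C@@]2(C)OC(C)=O)C(C)=CC[C@@H]13 | intermediate
4 | 8-acetoxycedr-2-en-12-al | CC1(C)[C@H]2C[C@@]3(CC[C@@]2(C)OC(C)=O)C(C=O)=CC[C@@H]13 | intermediate
5 | (2S)-8-acetoxycedran-12-al | CC1(C)[C@H]2C[C@@]3(CC[C@@]2(C)OC(C)=O)[C@@H](C=O)CC[C@@H]13 | intermediate
6 | dioxolane acetate (ethylene acetal of 5, not isolated) | CC1(C)[C@H]2C[C@@]3(CC[C@@]2(C)OC(C)=O)[C@@H](C4OCCO4)CC[C@@H]13 | intermediate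
7 | (2S)-12,12-ethylenedioxycedr-8-ene | CC1(C)[C@H]2C[C@@]3(CC=C2C)[C@@H](C4OCCO4)CC[C@@H]13 | intermediate
8 | (2S)-12,12-ethylenedioxycedr-8-en-15-al | CC1(C)[C@H]2C[C@@]3(CC=C2C=O)[C@@H](C4OCCO4)CC[C@@H]13 | intermediate
9 | (2S)-12,12-ethylenedioxycedr-8-en-15-oic acid | CC1(C)[C@H]2C[C@@]3(CC=C2C(=O)O)[C@@H](C4OCCO4)CC[C@@H]13 | intermediate
10 | tert-butyl (2S)-12,12-ethylenedioxycedr-8-en-15-oate | CC1(C)[C@H]2C[C@@]3(CC=C2C(=O)OC(C)(C)C)[C@@H](C4OCCO4)CC[C@@H]13 | intermediate
11 | tert-butyl (2S)-12,12-ethylenedioxy-10-oxocedr-8-en-15-oate | CC1(C)[C@H]2C[C@@]3(C(=O)C=C2C(=O)OC(C)(C)C)[C@@H](C4OCCO4)CC[C@@H]13 | intermediate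
12 | tert-butyl (2S,10S)-12,12-ethylenedioxy-10-hydroxycedr-8-en-15-oate | CC1(C)[C@H]2C[C@@]3([C@@H](O)C=C2C(=O)OC(C)(C)C)[C@@H](C4OCCO4)CC[C@@H]13 | intermediate
13 | succinic anhydride | O=C1CCC(=O)O1 | starting material
14 | C10 hydrogen succinate of 12 | CC1(C)[C@H]2C[C@@]3([C@@H](OC(=O)CCC(=O)O)C=C2C(=O)OC(C)(C)C)[C@@H](C4OCCO4)CC[C@@H]13 | intermediate
15 | heptane-1,7-diol | OCCCCCCCO | starting material
16 | 7-(tert-butyldimethylsilyloxy)heptan-1-ol | OCCCCCCCO[Si](C)(C)C(C)(C)C | intermediate
17 | 7-(tert-butyldimethylsilyloxy)heptanal | O=CCCCCCCO[Si](C)(C)C(C)(C)C | intermediate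
18 | 7-bromoheptanoic acid | OC(=O)CCCCCCBr | starting material
19 | (6-carboxyhexyl)triphenylphosphonium bromide | OC(=O)CCCCCC[P+](c1ccccc1)(c1ccccc1)c1ccccc1.[Br-] | intermediate
20 | sodium ylide carboxylate (not isolated) | [Na+].[O-]C(=O)CCCCCC=P(c1ccccc1)(c1ccccc1)c1ccccc1 | intermediate
21 | (Z)-14-(tert-butyldimethylsilyloxy)tetradec-7-enoic acid | OC(=O)CCCCC/C=C\CCCCCCO[Si](C)(C)C(C)(C)C | intermediate
22 | fully protected target | CC1(C)[C@H]2C[C@@]3([C@@H](OC(=O)CCCCCCC/C=C\CCCCCCO[Si](C)(C)C(C)(C)C)C=C2C(=O)OC(C)(C)C)[C@@H](C4OCCO4)CC[C@@H]13 | intermediate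
23 | target CNP0214056.2 | CC1(C)[C@H]2C[C@@]3([C@@H](OC(=O)CCCCCCC/C=C\CCCCCCO)C=C2C(=O)O)[C@@H](C=O)CC[C@@H]13 | target

**Step count**
Total step count: 17. Longest linear sequence: 13 (steps 1–11, 16, 17).

**Steps most likely to fail**

Step 16 (mixed Kolbe electrolysis).
- Homo-coupling and disproportionation of the two radicals may outrun the crossed coupling.
- The lipophilic acids may passivate the anode.
- The silyl ether may be lost slowly in methanol.

The fallback replaces radical–radical coupling by radical addition to an acceptor. It sets out from alcohol 12 and acid 21 and comes back at 22. Alcohol 12 is acylated with acryloyl chloride (Et3N, DMAP, CH2Cl2, 0 °C) to the C10 acrylate F1. Acid 21 is condensed with N-hydroxyphthalimide (DIC, DMAP, CH2Cl2) to the redox-active ester F2. A visible-light decarboxylative Giese reaction follows (Ru(bpy)3(PF6)2, Hantzsch ester, i-Pr2NEt, CH2Cl2, blue LED). It lets the C4' radical add to the unsubstituted acrylate terminus C3', which is far more reactive than the β-substituted ring enoate. Hydrogen transfer to C2' then gives 22.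

Step 1 (C–H hydroxylation). Site selectivity between C2–H and the ring-A methylene groups may be poor, and over-oxidation may set in. The fallback swaps oxygen insertion for radical halogenation and elimination. It sets out from 1 and comes back at 3. Free-radical chlorination with iodobenzene dichloride under irradiation (CH2Cl2, rt) relies on a bulky chain carrier that is strongly selective for tertiary C–H bonds, and should give the C2 tertiary chloride F3. Dehydrochlorination with DBU (toluene, 80 °C) then leads to alkene 3. The configuration of F3 at C2 is without consequence.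

Step 9 (γ-oxidation of the enoate). Hydrogen abstraction at the neopentyl, electron-poor C10H2 may be sluggish, so oxidant decay or attack at the acetal C–H may compete. The fallback changes the order of oxidation, so that C10 is oxidised while the alkene is still electron-rich. It sets out from 7 and comes back at 11.
- Allylic oxidation of 7 with CrO3·3,5-dimethylpyrazole (CH2Cl2, −20 °C), as in the conversion of α-pinene into verbenone, should give the enone F4.
- Riley oxidation of its β-methyl group (SeO2, pyridine, dioxane, 80 °C) gives the keto-enal F5.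
- Pinnick oxidation gives the keto acid F6.
- tert-Butyl trichloroacetimidate converts F6 into 11.

**Further compounds**
F1 | step 16 | C10 acrylate of 12 | CC1(C)[C@H]2C[C@@]3([C@@H](OC(=O)C=C)C=C2C(=O)OC(C)(C)C)[C@@H](C4OCCO4)CC[C@@H]13
F2 | step 16 | N-hydroxyphthalimide ester of 21 | O=C(CCCCC/C=C\CCCCCCO[Si](C)(C)C(C)(C)C)ON1C(=O)c2ccccc2C1=O
F3 | step 1 | 2-chlorocedryl acetate | CC1(C)[C@H]2C[C@@]3(CC[C@@]2(C)OC(C)=O)[C@@](Cl)(C)CC[C@@H]13
F4 | step 9 | (2S)-12,12-ethylenedioxycedr-8-en-10-one | CC1(C)[C@H]2C[C@@]3(C(=O)C=C2C)[C@@H](C4OCCO4)CC[C@@H]13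
F5 | step 9 | (2S)-12,12-ethylenedioxy-10-oxocedr-8-en-15-al | CC1(C)[C@H]2C[C@@]3(C(=O)C=C2C=O)[C@@H](C4OCCO4)CC[C@@H]13
F6 | step 9 | (2S)-12,12-ethylenedioxy-10-oxocedr-8-en-15-oic acid | CC1(C)[C@H]2C[C@@]3(C(=O)C=C2C(=O)O)[C@@H](C4OCCO4)CC[C@@H]13
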